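The 1,4-benzodioxin-2-one ring is read as a ring-expanded aurone: its lactone oxygen O1 sits on aromatic carbon C8a, ortho to the ether oxygen O4, so deleting O1 and joining C8a to carbonyl carbon C2 gives a (Z)-2-benzylidenebenzofuran-3(2H)-one, available by a simple aldol condensation. A Baeyer–Villiger oxidation then moves that aryl carbon from carbon to oxygen; in one operation this forms the aryl C–O(acyl) bond, enlarges the furanone to the dioxinone and passes on the Z-alkene unchanged. The precursor is the perbenzylated aurone that already carries the (E)-acrylate of (R)-danshensu at C5, attached by a Heck reaction.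

Key step: step 5

Remark: the SMILES is read as the (R)-configured lactate ester with a Z exocyclic alkene and an E acrylate; 5-bromobenzofuran-3(2H)-one, 3,4-bis(benzyloxy)benzaldehyde and sodium (R)-danshensu are taken as purchasable.

Step 1
Reactants: 1 5-bromobenzofuran-3(2H)-one; 2 3,4-bis(benzyloxy)benzaldehyde
Product: 3 (Z)-2-[3,4-bis(benzyloxy)benzylidene]-5-bromobenzofuran-3(2H)-one
Conditions: neutral Al2O3, CH2Cl2, rt, dark
Reagents that add atoms: none
Why: Aldol condensation of the acidic C2 methylene of the coumaranone with the aldehyde and loss of water should give the aurone as its thermodynamic Z isomer (aryl syn to the ring oxygen, away from the carbonyl).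

Step 2
Reactants: 4 sodium (R)-3-(3,4-dihydroxyphenyl)-2-hydroxypropanoate (sodium danshensu)
Product: 5 benzyl (R)-3-[3,4-bis(benzyloxy)phenyl]-2-hydroxypropanoate
Conditions: BnBr (3.3 equiv), K2CO3, DMF, rt, under Ar
Reagents that add atoms: benzyl bromide, BrCc1ccccc1
Why: Williamson O-alkylation of the two phenoxides and of the carboxylate; K2CO3 does not deprotonate the secondary alcohol, which stays free, and the stereocentre bought with 4 is not touched.

Step 3
Reactants: 5 benzyl (R)-3-[3,4-bis(benzyloxy)phenyl]-2-hydroxypropanoate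
Product: 6 benzyl (R)-2-(acryloyloxy)-3-[3,4-bis(benzyloxy)phenyl]propanoate
Conditions: acryloyl chloride, Et3N, CH2Cl2, 0 °C
Reagents that add atoms: acryloyl chloride, C=CC(=O)Cl
Why: O-acylation of the secondary alcohol by the acid chloride (nucleophilic acyl substitution) leaves the C–O bond at the stereocentre intact, so the R configuration is retained.

Step 4
Reactants: 3 (Z)-2-[3,4-bis(benzyloxy)benzylidene]-5-bromobenzofuran-3(2H)-one; 6 benzyl (R)-2-(acryloyloxy)-3-[3,4-bis(benzyloxy)phenyl]propanoate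
Product: 7 benzyl (R)-3-[3,4-bis(benzyloxy)phenyl]-2-{[(E)-3-{(Z)-2-[3,4-bis(benzyloxy)benzylidene]-3-oxo-2,3-dihydrobenzofuran-5-yl}acryloyl]oxy}propanoate
Conditions: Pd2(dba)3 (cat.), P(t-Bu)3 (cat.), Cy2NMe, 1,4-dioxane, rt to 40 °C, dark
Reagents that add atoms: none
Why: Mizoroki–Heck reaction: oxidative addition of zerovalent palladium into the C5–Br bond, syn insertion of the acrylate and syn β-hydride elimination should give the E-cinnamate, while the hindered amine and the low temperature spare the α-acyloxy ester stereocentre and the aurone.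

Step 5
Reactants: 7 benzyl (R)-3-[3,4-bis(benzyloxy)phenyl]-2-{[(E)-3-{(Z)-2-[3,4-bis(benzyloxy)benzylidene]-3-oxo-2,3-dihydrobenzofuran-5-yl}acryloyl]oxy}propanoate
Product: 9 benzyl (R)-3-[3,4-bis(benzyloxy)phenyl]-2-{[(E)-3-{(Z)-3-[3,4-bis(benzyloxy)benzylidene]-2-oxo-2,3-dihydro-1,4-benzodioxin-7-yl}acryloyl]oxy}propanoate, via Criegee peroxyester adduct 8 (not isolated)
Conditions: mCPBA (1.5 equiv), CF3CO2H (cat.), CH2Cl2, 0 °C to rt, dark
Reagents that add atoms: 3-chloroperoxybenzoic acid (mCPBA), O=C(OO)c1cccc(Cl)c1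
Why: The peracid adds to the C3 ketone of the aurone to give the Criegee adduct 8, in which the aromatic carbon C3a, antiperiplanar to the O–O bond, shifts from C3 to the proximal peroxide oxygen as 3-chlorobenzoate leaves, so the aryl C–O(acyl) bond forms in the same event that enlarges the ring. The closest known reaction type is the Baeyer–Villiger ring expansion of benzo-fused cyclic aryl ketones (1-indanones to dihydrocoumarins, chroman-4-ones to benzodioxepinones), together with the preferred migration of ortho- or para-alkoxyaryl groups in Baeyer–Villiger and Dakin oxidations. The six-membered 1,4-dioxin-2-one ring is closed by ring expansion of the five-membered furanone through a concerted 1,2-shift of carbon to oxygen, not by an end-to-end cyclisation. No stereocentre is created; the Z geometry of the exocyclic alkene is carried over because C2 and its double bond take no part, and the R centre is remote. The step needs aryl migration over migration of the alkenyl carbon C2, and oxygen insertion over epoxidation: the ring oxygen ortho to C3a makes the aryl carbon the better migrating terminus while C2 is the electron-poor α-carbon of a push-pull enol ether, and both alkenes are conjugated to carbonyl groups and hence poor partners for an electrophilic peracid.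

Step 6
Reactants: 9 benzyl (R)-3-[3,4-bis(benzyloxy)phenyl]-2-{[(E)-3-{(Z)-3-[3,4-bis(benzyloxy)benzylidene]-2-oxo-2,3-dihydro-1,4-benzodioxin-7-yl}acryloyl]oxy}propanoate
Product: 10 (R)-3-(3,4-dihydroxyphenyl)-2-{[(E)-3-{(Z)-3-(3,4-dihydroxybenzylidene)-2-oxo-2,3-dihydro-1,4-benzodioxin-7-yl}acryloyl]oxy}propanoic acid
Conditions: BCl3 (1 M in CH2Cl2, excess), C6HMe5 (excess), CH2Cl2, −78 to −20 °C; then THF/H2O
Reagents that add atoms: none
Why: Lewis-acid dealkylation of the four aryl benzyl ethers and the benzyl ester: BCl3 activates the oxygens and pentamethylbenzene traps the benzyl cations by Friedel–Crafts alkylation at low temperature, which should leave both alkenes, the aryl lactone, the cinnamate ester and the stereocentre untouched; the borates are hydrolysed on work-up.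

Compound list
1 | 5-bromobenzofuran-3(2H)-one | O=C1COc2ccc(Br)cc21 | starting material
2 | 3,4-bis(benzyloxy)benzaldehyde | O=Cc1ccc(OCc2ccccc2)c(OCc2ccccc2)c1 | starting material
3 | (Z)-2-[3,4-bis(benzyloxy)benzylidene]-5-bromobenzofuran-3(2H)-one | O=C1/C(=C/c2ccc(OCc3ccccc3)c(OCc3ccccc3)c2)Oc2ccc(Br)cc21 | intermediate
4 | sodium (R)-3-(3,4-dihydroxyphenyl)-2-hydroxypropanoate (sodium danshensu) | [Na+].[O-]C(=O)[C@H](O)Cc1ccc(O)c(O)c1 | starting material
5 | benzyl (R)-3-[3,4-bis(benzyloxy)phenyl]-2-hydroxypropanoate | O=C(OCc1ccccc1)[C@H](O)Cc1ccc(OCc2ccccc2)c(OCc2ccccc2)c1 | intermediate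
6 | benzyl (R)-2-(acryloyloxy)-3-[3,4-bis(benzyloxy)phenyl]propanoate | C=CC(=O)O[C@H](Cc1ccc(OCc2ccccc2)c(OCc2ccccc2)c1)C(=O)OCc1ccccc1 | intermediate
7 | benzyl (R)-3-[3,4-bis(benzyloxy)phenyl]-2-{[(E)-3-{(Z)-2-[3,4-bis(benzyloxy)benzylidene]-3-oxo-2,3-dihydrobenzofuran-5-yl}acryloyl]oxy}propanoate | O=C(/C=C/c1ccc2c(c1)C(=O)/C(=C/c1ccc(OCc3ccccc3)c(OCc3ccccc3)c1)O2)O[C@H](Cc1ccc(OCc2ccccc2)c(OCc2ccccc2)c1)C(=O)OCc1ccccc1 | intermediate
8 | Criegee adduct of 7: C3 carries OH and the (3-chlorobenzoyl)peroxy group, both C3 epimers | O=C(/C=C/c1ccc2c(c1)C(O)(OOC(=O)c1cccc(Cl)c1)/C(=C/c1ccc(OCc3ccccc3)c(OCc3ccccc3)c1)O2)O[C@H](Cc1ccc(OCc2ccccc2)c(OCc2ccccc2)c1)C(=O)OCc1ccccc1 | intermediate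
9 | benzyl (R)-3-[3,4-bis(benzyloxy)phenyl]-2-{[(E)-3-{(Z)-3-[3,4-bis(benzyloxy)benzylidene]-2-oxo-2,3-dihydro-1,4-benzodioxin-7-yl}acryloyl]oxy}propanoate | O=C(/C=C/c1ccc2c(c1)OC(=O)/C(=C/c1ccc(OCc3ccccc3)c(OCc3ccccc3)c1)O2)O[C@H](Cc1ccc(OCc2ccccc2)c(OCc2ccccc2)c1)C(=O)OCc1ccccc1 | intermediate
10 | (R)-3-(3,4-dihydroxyphenyl)-2-{[(E)-3-{(Z)-3-(3,4-dihydroxybenzylidene)-2-oxo-2,3-dihydro-1,4-benzodioxin-7-yl}acryloyl]oxy}propanoic acid | O=C(/C=C/c1ccc2c(c1)OC(=O)/C(=C/c1ccc(O)c(O)c1)O2)O[C@H](Cc1ccc(O)c(O)c1)C(=O)O | target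

Total step count: 6. Longest linear sequence: 5 steps (4 → 5 → 6 → 7 → 9 → 10).

Steps most likely to fail

1. Step 5. The peracid may epoxidise the exocyclic enol-ether alkene, the alkenyl carbon C2 may migrate in place of the aryl carbon, or the doubly conjugated ketone may not form the Criegee adduct. The fallback sets out from aldehyde 2 and acrylate 6 and returns at 9; it closes the same aryl C–O bond by copper catalysis. 4-Bromo-2-iodophenol is O-alkylated with chloroacetic acid (NaOH, H2O, reflux; then HCl) to 2-(4-bromo-2-iodophenoxy)acetic acid F1. Perkin condensation of F1 with 2 (Ac2O, Et3N, 110 °C) should give (Z)-3-[3,4-bis(benzyloxy)phenyl]-2-(4-bromo-2-iodophenoxy)acrylic acid F2, with the aryl group trans to the carboxyl group. Intramolecular Ullmann-type O-arylation of the carboxylate at the C–I bond (CuI, 1,10-phenanthroline, Cs2CO3, toluene, 90 °C) should then give (Z)-3-[3,4-bis(benzyloxy)benzylidene]-7-bromo-1,4-benzodioxin-2(3H)-one F3, the C–Br bond being left for the next step. Heck coupling of F3 with 6 under the conditions of step 4 leads to 9.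

2. Step 6. The Lewis acid may open the aryl lactone, the benzyl ester may cleave too slowly, or benzyl cations may alkylate the liberated catechol rings. The fallback sets out from 7 and returns at 10; it exchanges the protecting groups before the ring expansion, so that the last step is a Brønsted-acid acetal hydrolysis. Aurone 7, which has no lactone, is debenzylated (BCl3, C6HMe5, CH2Cl2, −78 °C; then H2O) to (R)-3-(3,4-dihydroxyphenyl)-2-{[(E)-3-{(Z)-2-(3,4-dihydroxybenzylidene)-3-oxo-2,3-dihydrobenzofuran-5-yl}acryloyl]oxy}propanoic acid F4. Exhaustive methoxymethylation (MOMCl, i-Pr2NEt, CH2Cl2, 0 °C) gives the methoxymethyl ester tetrakis(methoxymethyl) ether F5. Baeyer–Villiger ring expansion (mCPBA, CH2Cl2, 0 °C to rt) gives the corresponding (Z)-3-benzylidene-1,4-benzodioxin-2-one F6. Hydrolysis of all five acetal groups (CF3CO2H/CH2Cl2/H2O, 0 °C to rt) gives 10.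

3. Step 4. Oxidative addition into the electron-rich aryl bromide may be slow, and longer heating with base risks epimerisation of the α-acyloxy ester or degradation of the acrylate. The fallback sets out from 3 and 5 and returns at 7; it forms the C–C bond before the stereocentre is present. Heck coupling of 3 with acrylic acid under forcing conditions (Pd(OAc)2, P(o-tol)3, Et3N, DMF, 100 °C) gives (E)-3-{(Z)-2-[3,4-bis(benzyloxy)benzylidene]-3-oxo-2,3-dihydrobenzofuran-5-yl}acrylic acid F7. Steglich esterification of F7 with alcohol 5 (EDC, DMAP cat., CH2Cl2, 0 °C to rt) gives 7.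

Further compounds
F1 | step 5 | 2-(4-bromo-2-iodophenoxy)acetic acid | OC(=O)COc1ccc(Br)cc1I
F2 | step 5 | (Z)-3-[3,4-bis(benzyloxy)phenyl]-2-(4-bromo-2-iodophenoxy)acrylic acid | OC(=O)/C(=C/c1ccc(OCc2ccccc2)c(OCc2ccccc2)c1)Oc1ccc(Br)cc1I
F3 | step 5 | (Z)-3-[3,4-bis(benzyloxy)benzylidene]-7-bromo-1,4-benzodioxin-2(3H)-one | Brc1ccc2c(c1)OC(=O)/C(=C/c1ccc(OCc3ccccc3)c(OCc3ccccc3)c1)O2
F4 | step 6 | (R)-3-(3,4-dihydroxyphenyl)-2-{[(E)-3-{(Z)-2-(3,4-dihydroxybenzylidene)-3-oxo-2,3-dihydrobenzofuran-5-yl}acryloyl]oxy}propanoic acid | O=C(/C=C/c1ccc2c(c1)C(=O)/C(=C/c1ccc(O)c(O)c1)O2)O[C@H](Cc1ccc(O)c(O)c1)C(=O)O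
F5 | step 6 | methoxymethyl (R)-3-[3,4-bis(methoxymethoxy)phenyl]-2-{[(E)-3-{(Z)-2-[3,4-bis(methoxymethoxy)benzylidene]-3-oxo-2,3-dihydrobenzofuran-5-yl}acryloyl]oxy}propanoate | O=C(/C=C/c1ccc2c(c1)C(=O)/C(=C/c1ccc(OCOC)c(OCOC)c1)O2)O[C@H](Cc1ccc(OCOC)c(OCOC)c1)C(=O)OCOC
F6 | step 6 | methoxymethyl (R)-3-[3,4-bis(methoxymethoxy)phenyl]-2-{[(E)-3-{(Z)-3-[3,4-bis(methoxymethoxy)benzylidene]-2-oxo-2,3-dihydro-1,4-benzodioxin-7-yl}acryloyl]oxy}propanoate | O=C(/C=C/c1ccc2c(c1)OC(=O)/C(=C/c1ccc(OCOC)c(OCOC)c1)O2)O[C@H](Cc1ccc(OCOC)c(OCOC)c1)C(=O)OCOC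
F7 | step 4 | (E)-3-{(Z)-2-[3,4-bis(benzyloxy)benzylidene]-3-oxo-2,3-dihydrobenzofuran-5-yl}acrylic acid | OC(=O)/C=C/c1ccc2c(c1)C(=O)/C(=C/c1ccc(OCc3ccccc3)c(OCc3ccccc3)c1)O2
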